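(The earlier runs and the new flask stem from a simulated flask on assumed constants, and the scatter is random.)

3.07 mM of reagent is the crossover concentration: the [reagent] at which starting material goes as fast by a route through reagent as by its step to target, a selectivity factor in concentration form. We read it from Friday's run, where target stood at 4.0% after 30.0 h and 4.1% after 40.0 h. We take that stall as starting material lost; target's share of the loss is then crossover over [reagent], so crossover is the plateau times the 75 mM charged. The scatter of 0.5 percentage points puts 12.2% of uncertainty on it.

| flask | starting material | reagent | remark | time |
|---|---|---|---|---|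
| Saturday's | 38 mM | 34.2 mM | run made earlier |  |
| Monday's | 38 mM | 48 mM | run made earlier |  |
| Friday's | 38 mM | 75 mM | run made earlier |  |
| Thursday's | 57 mM | 34.2 mM | run made earlier |  |
| larch | 38 mM | 34.2 mM | everything together at the start | 50 h |
| oak | 38 mM | 34.2 mM (in portions, 2, over 30 h) | first portion at the start, last at 30 h | 50 h |
| cedar | 38 mM | 34.2 mM (fed, over 30 h) | all else is in the flask from the start; the feed brings no volume worth counting | 50 h |
| alder | 38 mM (fed, over 30 h) | 34.2 mM | all else is in the flask from the start; the feed brings no volume worth counting | 50 h |

- Saturday's (time / h: target / %, side product / %): 5.00: 1.5, 0.5; 10.0: 2.6, 0.2; 15.0: 3.1, 1.5; 20.0: 4.6, 0; 25.0: 5.2, 0; 30.0: 6.2, 1.2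
- Monday's (time / h: target / %, side product / %): 3.00: 0.5, 0.5; 5.00: 2.2, 0; 8.00: 1.1, 0; 15.0: 3.5, 0.5; 25.0: 4.5, 0.6; 40.0: 6.7, 1.9
- Friday's (time / h: target / %, side product / %): 2.50: 0.9, 0; 8.00: 1.9, 0.2; 15.0: 2.4, 0; 20.0: 3.4, 1.0; 30.0: 4.0, 2.1; 40.0: 4.1, 2.2
- Thursday's (time / h: target / %, side product / %): 4.00: 1.6, 0.6; 10.0: 2.2, 0; 20.0: 3.8, 0.5; 30.0: 5.8, 0.5; 40.0: 8.4, 1.0

(standard deviation of a reading: 0.5 percentage points)

- what was read earlier has a scatter of 0.5 percentage points, one standard deviation

1. the flask that comes out highest in share of target in target plus side product, or "all alike" when all lie within 1.5 percentage points (larch / oak / cedar / alder / all alike)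
2. share of target in target plus side product at the end, larch
3. share of target in target plus side product at the end, oak
4. share of target in target plus side product at the end, cedar
5. share of target in target plus side product at the end, alder

Now the rate in larch, by our own reckoning. Target starts at 0.00260 /h of the charge, read over the first 10.0 h of Saturday's run, which has the same charges. The reagent route starts 11.1 times faster, so that route takes starting material at 0.0289 /h at the start, and we leave target's own smaller step out of the slowing. Starting material and reagent fall together from nearly equal charges, so we treat that route as second order, and by our reckoning the target rate is divided by 2.45 at 50 h. Summed over the run, this slowing gives crossover over [reagent] times the logarithm of that factor: target 8.04%, less than the 13.0% of an unslowed rate.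

The forecast gives larch 80%, oak 83%, cedar 82% and alder 85%, and names alder highest, calling reagent “roughly zero order there”. We part from it there, since our target rate slows with reagent.

The flasks end at larch 82.7%, oak 91.1%, cedar 92.8% and alder 88.3%, so cedar stands highest.

    starting material + reagent → intermediate A (k = 1.10 /M/h)
    intermediate A → intermediate B (k = 0.00250 /h)
    starting material → target (k = 0.00310 /h)
    intermediate B → side product (k = 0.0240 /h)

Larch holds target 8.31% at 50.0 h, against our 8.04%, and starting material 31.0%, against our 40.9%, and the forecast stood 11 points below cedar. The neighbour of larch charged with 140 mM of reagent takes the same reckoning: [reagent] is 45.6 times crossover, so target's share of the starting material lost is 2.19%. That neighbour has 0.221% of its starting material left at 50.0 h and holds target 2.28%. Its share of target in target plus side product is 37.4%, with 87.6% standing as intermediate A.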